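**Retrosynthetic overview**
1. Numbering: the core is 2,9-dioxabicyclo[3.3.1]nona-3,7-diene (C1 ketal carbon, O2, C3, C4, C5, C6, C7, C8, O9); ring A = O2–C3=C4–C5–O9–C1, ring B = C1–C8=C7–C6–C5–O9; the chain on C3 is C1′–C9′ (C2′ on C3, C3′ the ketone).
2. Key disconnection: the tetrasubstituted enol-ether bond C3=C4, closed by ring-closing olefin metathesis between an O2-bound C3=CH2 enol ether and an isopropenyl group (C4) on C5; it opens ring A, removes the three-atom bridge and splits the molecule into a western C12 and an eastern C11 half.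
3. Enabling feature: on ring B the ketal oxygen O2 (on C1) and the C4 alkene (on C5) are cis and 1,3-related across O9, and both can stand axial (anomeric effect at C1), so the two alkenes meet above O9 and ring A closes as an unstrained six-membered ring.
4. O2–C3 is made as an ester: EtLi adds to the ring B lactone and the lithium hemiketalate is acylated by the western acid chloride (sets C1), then the ester C=O is methylenated; ring B comes first, from methacrylate ring-closing metathesis on the anti-crotylation product of methacrolein (sets C5, C6).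
5. Western acid by Evans alkylation (C4′) and Evans syn-aldol (C2′); C3′ stays a silyl ether and is oxidised last; ring order: ring B (step 11), then ring A (step 14).

Key step: step 14

Remark: in step 9 the (S)-catalyst is assigned by analogy with simple aldehydes (Si-face addition); if the facial sense were the opposite one, the (R)-catalyst would be taken, and the configuration of 16 would be checked before going on.

Remark: in the SMILES of the Tebbe reagent and of titanocene oxide the cyclopentadienyl rings are written σ-bonded, and the Ti–Cl–Al bridge of the Tebbe reagent is written in its charge-separated (chloronium/aluminate) form.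

**Route**

Step 1
Reactants: 1 (2E)-2-methylpent-2-enal
Product: 2 (2E)-2-methylpent-2-en-1-ol
Conditions: NaBH4, CeCl3·7H2O, MeOH, 0 °C
Reagents that add atoms: none
Why: Luche 1,2-reduction should give the allylic alcohol without conjugate reduction or loss of the E geometry.

Step 2
Reactants: 2 (2E)-2-methylpent-2-en-1-ol
Product: 3 (2E)-1-bromo-2-methylpent-2-ene
Conditions: PBr3, pyridine (cat.), Et2O, 0 °C
Reagents that add atoms: phosphorus tribromide, BrP(Br)Br
Why: Bromination of a primary allylic alcohol with PBr3 at low temperature should proceed by direct substitution with little allylic transposition.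

Step 3
Reactants: 4 (4S)-4-benzyl-3-propanoyl-1,3-oxazolidin-2-one; 3 (2E)-1-bromo-2-methylpent-2-ene
Product: 6 (4S)-4-benzyl-3-[(2R,4E)-2,4-dimethylhept-4-enoyl]-1,3-oxazolidin-2-one, via sodium enolate 5 (not isolated)
Conditions: NaN(SiMe3)2, THF, −78 °C; then 3, −78 to −40 °C
Reagents that add atoms: none
Why: Evans asymmetric alkylation, in which the chelated Z-enolate is alkylated on the face away from the benzyl group, should set the later C4′ as R.

Step 4
Reactants: 6 (4S)-4-benzyl-3-[(2R,4E)-2,4-dimethylhept-4-enoyl]-1,3-oxazolidin-2-one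
Product: 7 (2R,4E)-2,4-dimethylhept-4-en-1-ol
Conditions: LiBH4, MeOH, Et2O, 0 °C
Reagents that add atoms: none
Why: Reductive removal of the auxiliary at the exocyclic carbonyl should give the primary alcohol without touching the α-stereocentre.

Step 5
Reactants: 7 (2R,4E)-2,4-dimethylhept-4-en-1-ol
Product: 8 (2R,4E)-2,4-dimethylhept-4-enal
Conditions: Dess–Martin periodinane, NaHCO3, CH2Cl2, 0 °C to rt; used crude
Reagents that add atoms: none
Why: Buffered Dess–Martin oxidation should give the α-branched aldehyde without epimerisation if it is used at once.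

Step 6
Reactants: 9 (4R)-4-benzyl-3-propanoyl-1,3-oxazolidin-2-one; 8 (2R,4E)-2,4-dimethylhept-4-enal
Product: 11 (4R)-4-benzyl-3-[(2R,3S,4R,6E)-3-hydroxy-2,4,6-trimethylnon-6-enoyl]-1,3-oxazolidin-2-one, via dibutylboron enolate 10 (not isolated)
Conditions: Bu2BOTf, Et3N, CH2Cl2, −78 to 0 °C; then 8, −78 to 0 °C; pH 7 buffer, MeOH, H2O2
Reagents that add atoms: none
Why: Evans syn-aldol through the Z-boron enolate and a chair Zimmerman–Traxler transition state should set C2 (the later C2′) as R under auxiliary control, the C3 carbinol (2,3-syn) being oxidised later.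

Step 7
Reactants: 11 (4R)-4-benzyl-3-[(2R,3S,4R,6E)-3-hydroxy-2,4,6-trimethylnon-6-enoyl]-1,3-oxazolidin-2-one
Product: 12 (4R)-4-benzyl-3-[(2R,3S,4R,6E)-3-(tert-butyldimethylsilyloxy)-2,4,6-trimethylnon-6-enoyl]-1,3-oxazolidin-2-one
Conditions: TBSOTf, 2,6-lutidine, CH2Cl2, −78 to 0 °C
Reagents that add atoms: tert-butyldimethylsilyl triflate, CC(C)(C)[Si](C)(C)OS(=O)(=O)C(F)(F)F
Why: Silylation with the silyl triflate should protect the hindered secondary alcohol and block retro-aldol in the later steps.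

Step 8
Reactants: 12 (4R)-4-benzyl-3-[(2R,3S,4R,6E)-3-(tert-butyldimethylsilyloxy)-2,4,6-trimethylnon-6-enoyl]-1,3-oxazolidin-2-one
Product: 14 (2R,3S,4R,6E)-3-(tert-butyldimethylsilyloxy)-2,4,6-trimethylnon-6-enoic acid, via lithium peroxycarboxylate 13 (not isolated)
Conditions: LiOH, H2O2, THF/H2O, 0 °C; Na2SO3; HCl to pH 3
Reagents that add atoms: lithium hydroperoxide (from LiOH and H2O2), [Li+].[O-]O
Why: Hydroperoxide cleaves the exocyclic imide carbonyl selectively and without epimerisation, and sulfite reduces the peracid to the acid.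

Step 9
Reactants: 15 2-methylprop-2-enal (methacrolein)
Product: 16 (3S,4S)-2,4-dimethylhexa-1,5-dien-3-ol
Conditions: (E)-crotylboronic acid pinacol ester, (S)-TRIP [(S)-3,3′-bis(2,4,6-triisopropylphenyl)-1,1′-binaphthyl-2,2′-diyl hydrogen phosphate] (5 mol %), 4 Å MS, toluene, −30 °C; aqueous work-up
Reagents that add atoms: (E)-crotylboronic acid pinacol ester, C/C=C/CB1OC(C)(C)C(C)(C)O1
Why: Chiral-phosphoric-acid-catalysed crotylboration through a closed chair transition state should turn the E-crotyl geometry into the anti relationship and, by Si-face addition, set the later C5 and C6 of the bicycle.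

Step 10
Reactants: 16 (3S,4S)-2,4-dimethylhexa-1,5-dien-3-ol
Product: 17 (3S,4S)-2,4-dimethylhexa-1,5-dien-3-yl 2-methylprop-2-enoate
Conditions: methacryloyl chloride, Et3N, DMAP (cat.), CH2Cl2, 0 °C
Reagents that add atoms: methacryloyl chloride, CC(=C)C(=O)Cl
Why: DMAP-catalysed acylation of the secondary allylic alcohol should give the methacrylate without affecting the stereocentres.

Step 11
Reactants: 17 (3S,4S)-2,4-dimethylhexa-1,5-dien-3-yl 2-methylprop-2-enoate
Product: 18 (5S,6S)-3,5-dimethyl-6-(prop-1-en-2-yl)-5,6-dihydro-2H-pyran-2-one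
Conditions: second-generation Grubbs catalyst RuCl2(=CHPh)(PCy3)(H2IMes) (5 mol %), toluene (5 mM), 80 °C
Reagents that add atoms: none
Why: Ring-closing metathesis of the methacrylate with the monosubstituted vinyl group should close ring B as the six-membered lactone with the cis C7=C8 alkene, the isopropenyl group standing by because its closure would need a five-membered ring with a tetrasubstituted alkene.

Step 12
Reactants: 18 (5S,6S)-3,5-dimethyl-6-(prop-1-en-2-yl)-5,6-dihydro-2H-pyran-2-one; 14 (2R,3S,4R,6E)-3-(tert-butyldimethylsilyloxy)-2,4,6-trimethylnon-6-enoic acid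
Product: 21 (2S,5S,6S)-2-ethyl-3,5-dimethyl-6-(prop-1-en-2-yl)-5,6-dihydro-2H-pyran-2-yl (2R,3S,4R,6E)-3-(tert-butyldimethylsilyloxy)-2,4,6-trimethylnon-6-enoate, via acid chloride 19 (not isolated), via lithium hemiketalate 20 (not isolated)
Conditions: flask 1: 14, 1-chloro-N,N,2-trimethylprop-1-en-1-amine, CH2Cl2, 0 °C to rt; flask 2: 18, EtLi, Et2O/THF, −78 °C; then contents of flask 1, −78 to −40 °C; Et3N, NaHCO3 (aq); Et3N-deactivated silica
Reagents that add atoms: ethyllithium, [Li]CC
Why: Axial 1,2-addition of EtLi to the lactone carbonyl should place ethyl trans and the alkoxide oxygen cis to the isopropenyl group, and this lithium hemiketalate is trapped as its ester before it can ring-open (as in ester formation from lithium tert-alkoxides and acid chlorides and in one-pot acylation of lactol alkoxides), which fixes the later C1 kinetically.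

Step 13
Reactants: 21 (2S,5S,6S)-2-ethyl-3,5-dimethyl-6-(prop-1-en-2-yl)-5,6-dihydro-2H-pyran-2-yl (2R,3S,4R,6E)-3-(tert-butyldimethylsilyloxy)-2,4,6-trimethylnon-6-enoate
Product: 22 tert-butyl{[(3R,4S,5R,7E)-2-{[(2S,5S,6S)-2-ethyl-3,5-dimethyl-6-(prop-1-en-2-yl)-5,6-dihydro-2H-pyran-2-yl]oxy}-3,5,7-trimethyldeca-1,7-dien-4-yl]oxy}dimethylsilane (the ester C=O of 21 turned into C=CH2)
Conditions: Tebbe reagent Cp2Ti(μ-CH2)(μ-Cl)AlMe2, pyridine, THF/toluene, −40 to 0 °C; NaOH (aq); basic Al2O3, kept cold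
Reagents that add atoms: Tebbe reagent, C[Al-]1(C)C[Ti]([Cl+]1)(C1C=CC=C1)C1C=CC=C1
Why: Titanium-methylidene carbonyl methylenation of an ester, known for anomeric esters (giving alkenyl glycosides), should turn the acyloxy ketal into the O-alkenyl ketal without base or heat, so that neither C2′ nor the allyl vinyl ether is put at risk.

Step 14
Reactants: 22 tert-butyl{[(3R,4S,5R,7E)-2-{[(2S,5S,6S)-2-ethyl-3,5-dimethyl-6-(prop-1-en-2-yl)-5,6-dihydro-2H-pyran-2-yl]oxy}-3,5,7-trimethyldeca-1,7-dien-4-yl]oxy}dimethylsilane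
Product: 23 tert-butyl{[(2R,3S,4R,6E)-2-[(1S,5S,6S)-1-ethyl-4,6,8-trimethyl-2,9-dioxabicyclo[3.3.1]nona-3,7-dien-3-yl]-4,6-dimethylnon-6-en-3-yl]oxy}dimethylsilane
Conditions: Mo(=CHCMe2Ph)(=N-2,6-iPr2C6H3)[OCMe(CF3)2]2 (20 mol %), benzene (2 mM), 25 to 50 °C, argon sweep
Reagents that add atoms: none
Why: Proposed new method: the molybdenum alkylidene should exchange with the isopropenyl group on C5 by [2+2] cycloaddition and cycloreversion to give a Mo=C4 alkylidene, which adds across the enol ether C3=CH2 held on the same face through O2–C1–O9, and cycloreversion of that metallacyclobutane releases the C3=C4 bond and ethylene. The closest known reaction types are the enol ether–olefin ring-closing metathesis of methylenated olefinic esters to cyclic enol ethers with molybdenum alkylidenes and the molybdenum-catalysed ring-closing metathesis of two 1,1-disubstituted alkenes to tetrasubstituted cycloalkenes; new here is their combination in a tetrasubstituted enol-ether bond closed across a ketal tether. Ring A (O2–C3=C4–C5–O9–C1) closes as a six-membered ring bridging C1 and C5 of ring B, which creates the 2,9-dioxabicyclo[3.3.1]nona-3,7-diene skeleton and joins the two halves at the most hindered bond. No stereocentre is formed: C1, C5 and C6 come from steps 12 and 9, and the C3=C4 geometry is fixed by the ring. The step needs cyclisation to win over oligomerisation, over [3,3] rearrangement of the allyl vinyl ether and over metathesis at the two trisubstituted alkenes; the cis placement of O2 and the isopropenyl group across O9 with O2 axial by the anomeric effect, high dilution, a temperature at or below 50 °C and the inertness of trisubstituted alkenes should secure this.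

Step 15
Reactants: 23 tert-butyl{[(2R,3S,4R,6E)-2-[(1S,5S,6S)-1-ethyl-4,6,8-trimethyl-2,9-dioxabicyclo[3.3.1]nona-3,7-dien-3-yl]-4,6-dimethylnon-6-en-3-yl]oxy}dimethylsilane
Product: 24 (2R,3S,4R,6E)-2-[(1S,5S,6S)-1-ethyl-4,6,8-trimethyl-2,9-dioxabicyclo[3.3.1]nona-3,7-dien-3-yl]-4,6-dimethylnon-6-en-3-ol
Conditions: Bu4NF, THF, 25 to 40 °C; NH4Cl (aq)
Reagents that add atoms: none
Why: Fluoride desilylation is basic and should leave the acid-labile enol ketal intact.

Step 16
Reactants: 24 (2R,3S,4R,6E)-2-[(1S,5S,6S)-1-ethyl-4,6,8-trimethyl-2,9-dioxabicyclo[3.3.1]nona-3,7-dien-3-yl]-4,6-dimethylnon-6-en-3-ol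
Product: 25 (2S,4R,6E)-2-[(1S,5S,6S)-1-ethyl-4,6,8-trimethyl-2,9-dioxabicyclo[3.3.1]nona-3,7-dien-3-yl]-4,6-dimethylnon-6-en-3-one (CNP0232650.2)
Conditions: Dess–Martin periodinane, NaHCO3, CH2Cl2, 0 °C
Reagents that add atoms: none
Why: Buffered Dess–Martin oxidation under near-neutral conditions should unmask the C3′ ketone last, so that C2′ and C4′ are not epimerised and the C3=C4 enol ether does not move into conjugation.

**Compound list**
1 | (2E)-2-methylpent-2-enal | CC/C=C(\C)C=O | starting material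
2 | (2E)-2-methylpent-2-en-1-ol | CC/C=C(\C)CO | intermediate
3 | (2E)-1-bromo-2-methylpent-2-ene | CC/C=C(\C)CBr | intermediate
4 | (4S)-4-benzyl-3-propanoyl-1,3-oxazolidin-2-one | CCC(=O)N1[C@@H](Cc2ccccc2)COC1=O | starting material
5 | sodium Z-enolate of 4 | C/C=C(\[O-])N1[C@@H](Cc2ccccc2)COC1=O.[Na+] | intermediate
6 | (4S)-4-benzyl-3-[(2R,4E)-2,4-dimethylhept-4-enoyl]-1,3-oxazolidin-2-one | CC/C=C(\C)C[C@@H](C)C(=O)N1[C@@H](Cc2ccccc2)COC1=O | intermediate
7 | (2R,4E)-2,4-dimethylhept-4-en-1-ol | CC/C=C(\C)C[C@@H](C)CO | intermediate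
8 | (2R,4E)-2,4-dimethylhept-4-enal | CC/C=C(\C)C[C@@H](C)C=O | intermediate
9 | (4R)-4-benzyl-3-propanoyl-1,3-oxazolidin-2-one | CCC(=O)N1[C@H](Cc2ccccc2)COC1=O | starting material
10 | dibutylboron Z-enolate of 9 | C/C=C(\OB(CCCC)CCCC)N1[C@H](Cc2ccccc2)COC1=O | intermediate
11 | (4R)-4-benzyl-3-[(2R,3S,4R,6E)-3-hydroxy-2,4,6-trimethylnon-6-enoyl]-1,3-oxazolidin-2-one | CC/C=C(\C)C[C@@H](C)[C@H](O)[C@@H](C)C(=O)N1[C@H](Cc2ccccc2)COC1=O | intermediate
12 | (4R)-4-benzyl-3-[(2R,3S,4R,6E)-3-(tert-butyldimethylsilyloxy)-2,4,6-trimethylnon-6-enoyl]-1,3-oxazolidin-2-one | CC/C=C(\C)C[C@@H](C)[C@H](O[Si](C)(C)C(C)(C)C)[C@@H](C)C(=O)N1[C@H](Cc2ccccc2)COC1=O | intermediate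
13 | lithium (2R,3S,4R,6E)-3-(tert-butyldimethylsilyloxy)-2,4,6-trimethylnon-6-eneperoxoate | CC/C=C(\C)C[C@@H](C)[C@H](O[Si](C)(C)C(C)(C)C)[C@@H](C)C(=O)O[O-].[Li+] | intermediate
14 | (2R,3S,4R,6E)-3-(tert-butyldimethylsilyloxy)-2,4,6-trimethylnon-6-enoic acid | CC/C=C(\C)C[C@@H](C)[C@H](O[Si](C)(C)C(C)(C)C)[C@@H](C)C(=O)O | intermediate
15 | 2-methylprop-2-enal | CC(=C)C=O | starting material
16 | (3S,4S)-2,4-dimethylhexa-1,5-dien-3-ol | CC(=C)[C@@H](O)[C@@H](C)C=C | intermediate
17 | (3S,4S)-2,4-dimethylhexa-1,5-dien-3-yl 2-methylprop-2-enoate | CC(=C)[C@@H](OC(=O)C(C)=C)[C@@H](C)C=C | intermediate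
18 | (5S,6S)-3,5-dimethyl-6-(prop-1-en-2-yl)-5,6-dihydro-2H-pyran-2-one | CC(=C)[C@H]1OC(=O)C(C)=C[C@@H]1C | intermediate
19 | (2R,3S,4R,6E)-3-(tert-butyldimethylsilyloxy)-2,4,6-trimethylnon-6-enoyl chloride | CC/C=C(\C)C[C@@H](C)[C@H](O[Si](C)(C)C(C)(C)C)[C@@H](C)C(=O)Cl | intermediate
20 | lithium (2R,5S,6S)-2-ethyl-3,5-dimethyl-6-(prop-1-en-2-yl)-5,6-dihydro-2H-pyran-2-olate | CC(=C)[C@H]1O[C@@](CC)([O-])C(C)=C[C@@H]1C.[Li+] | intermediate
21 | (2S,5S,6S)-2-ethyl-3,5-dimethyl-6-(prop-1-en-2-yl)-5,6-dihydro-2H-pyran-2-yl (2R,3S,4R,6E)-3-(tert-butyldimethylsilyloxy)-2,4,6-trimethylnon-6-enoate | CC/C=C(\C)C[C@@H](C)[C@H](O[Si](C)(C)C(C)(C)C)[C@@H](C)C(=O)O[C@]1(CC)O[C@H](C(C)=C)[C@@H](C)C=C1C | intermediate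
22 | tert-butyl{[(3R,4S,5R,7E)-2-{[(2S,5S,6S)-2-ethyl-3,5-dimethyl-6-(prop-1-en-2-yl)-5,6-dihydro-2H-pyran-2-yl]oxy}-3,5,7-trimethyldeca-1,7-dien-4-yl]oxy}dimethylsilane | CC/C=C(\C)C[C@@H](C)[C@H](O[Si](C)(C)C(C)(C)C)[C@@H](C)C(=C)O[C@]1(CC)O[C@H](C(C)=C)[C@@H](C)C=C1C | intermediate
23 | tert-butyl{[(2R,3S,4R,6E)-2-[(1S,5S,6S)-1-ethyl-4,6,8-trimethyl-2,9-dioxabicyclo[3.3.1]nona-3,7-dien-3-yl]-4,6-dimethylnon-6-en-3-yl]oxy}dimethylsilane | CC/C=C(\C)C[C@@H](C)[C@H](O[Si](C)(C)C(C)(C)C)[C@@H](C)C1=C(C)[C@H]2O[C@@](CC)(O1)C(C)=C[C@@H]2C | intermediate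
24 | (2R,3S,4R,6E)-2-[(1S,5S,6S)-1-ethyl-4,6,8-trimethyl-2,9-dioxabicyclo[3.3.1]nona-3,7-dien-3-yl]-4,6-dimethylnon-6-en-3-ol | CC/C=C(\C)C[C@@H](C)[C@H](O)[C@@H](C)C1=C(C)[C@H]2O[C@@](CC)(O1)C(C)=C[C@@H]2C | intermediate
25 | (2S,4R,6E)-2-[(1S,5S,6S)-1-ethyl-4,6,8-trimethyl-2,9-dioxabicyclo[3.3.1]nona-3,7-dien-3-yl]-4,6-dimethylnon-6-en-3-one | CC/C=C(\C)C[C@@H](C)C(=O)[C@@H](C)C1=C(C)[C@H]2O[C@@](CC)(O1)C(C)=C[C@@H]2C | target

**Step count and risks**
Total step count: 16. Longest linear sequence: 13 steps (steps 1–8, then 12–16); steps 9–11 form the convergent eastern branch.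

Steps most likely to fail:

1. Step 14. What may go wrong: the catalyst may not bring two 1,1-disubstituted alkenes together into a tetrasubstituted alkene (slow loading on the isopropenyl group, unproductive carbene on the enol ether), so that oligomerisation, catalyst decay or thermal [3,3] rearrangement of the allyl vinyl ether take over. Fallback, which closes ring A at a trisubstituted C3=C4 and adds the C4 methyl afterwards; it sets out from acid 14 and comes back at 23. (E)-But-2-enal is crotylated as in step 9 to (2E,4R,5S)-5-methylhepta-2,6-dien-4-ol F1, which is acylated as in step 10 to (2E,4R,5S)-5-methylhepta-2,6-dien-4-yl 2-methylprop-2-enoate F2 and closed as in step 11 to (5S,6R)-3,5-dimethyl-6-[(1E)-prop-1-en-1-yl]-5,6-dihydro-2H-pyran-2-one F3. EtLi addition gives the lithium hemiketalate F4, which is acylated by acid chloride 19 (made from 14 as in step 12) to the acyloxy ketal F5, and Tebbe methylenation as in step 13 gives the O-alkenyl ketal F6. Enol ether–olefin ring-closing metathesis to a trisubstituted cyclic enol ether, a closely precedented case (second-generation Hoveyda–Grubbs catalyst RuCl2(=CH-2-iPrOC6H4)(H2IMes), toluene, 60 °C, loss of propene), should give the 4-desmethyl bicycle F7. Iodination at C4 as practised on glycals (N-iodosuccinimide, AgNO3 cat., MeCN) should give the 4-iodo bicycle F8, and Suzuki–Miyaura methylation (trimethylboroxine, Pd(dppf)Cl2, K2CO3, dioxane/H2O) returns to 23.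

2. Step 12. What may go wrong: the lithium hemiketalate may ring-open to the keto alkoxide before it is acylated, so that the acyl group ends on the secondary oxygen, or the tertiary allylic acyloxy ketal may ionise on work-up with loss of the C1 configuration.

3. Step 13. What may go wrong: the aluminium Lewis acid may strip the acyloxy group from the tertiary allylic C1, or the enol ether may be lost by hydrolysis or rearrangement during isolation. Fallback, which sets out from ester 21 and comes back at 23 without any isolated enol ether: an olefinic-ester cyclisation with an amine-buffered reduced titanium ethylidene (TiCl4, Zn, PbCl2 cat., TMEDA, CH3CHBr2, THF/CH2Cl2, 25 to 65 °C). The titanium alkylidene exchanges at the isopropenyl group with loss of propene and then olefinates the ester carbonyl intramolecularly. This fallback makes no new compound.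

**Further compounds**
F1 | step 14 | (2E,4R,5S)-5-methylhepta-2,6-dien-4-ol | C/C=C/[C@@H](O)[C@@H](C)C=C
F2 | step 14 | (2E,4R,5S)-5-methylhepta-2,6-dien-4-yl 2-methylprop-2-enoate | C/C=C/[C@@H](OC(=O)C(C)=C)[C@@H](C)C=C
F3 | step 14 | (5S,6R)-3,5-dimethyl-6-[(1E)-prop-1-en-1-yl]-5,6-dihydro-2H-pyran-2-one | C/C=C/[C@H]1OC(=O)C(C)=C[C@@H]1C
F4 | step 14 | lithium (2R,5S,6R)-2-ethyl-3,5-dimethyl-6-[(1E)-prop-1-en-1-yl]-5,6-dihydro-2H-pyran-2-olate | C/C=C/[C@H]1O[C@@](CC)([O-])C(C)=C[C@@H]1C.[Li+]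
F5 | step 14 | (2S,5S,6R)-2-ethyl-3,5-dimethyl-6-[(1E)-prop-1-en-1-yl]-5,6-dihydro-2H-pyran-2-yl (2R,3S,4R,6E)-3-(tert-butyldimethylsilyloxy)-2,4,6-trimethylnon-6-enoate | CC/C=C(\C)C[C@@H](C)[C@H](O[Si](C)(C)C(C)(C)C)[C@@H](C)C(=O)O[C@]1(CC)O[C@H](/C=C/C)[C@@H](C)C=C1C
F6 | step 14 | tert-butyl{[(3R,4S,5R,7E)-2-{[(2S,5S,6R)-2-ethyl-3,5-dimethyl-6-[(1E)-prop-1-en-1-yl]-5,6-dihydro-2H-pyran-2-yl]oxy}-3,5,7-trimethyldeca-1,7-dien-4-yl]oxy}dimethylsilane | CC/C=C(\C)C[C@@H](C)[C@H](O[Si](C)(C)C(C)(C)C)[C@@H](C)C(=C)O[C@]1(CC)O[C@H](/C=C/C)[C@@H](C)C=C1C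
F7 | step 14 | tert-butyl{[(2R,3S,4R,6E)-2-[(1S,5S,6S)-1-ethyl-6,8-dimethyl-2,9-dioxabicyclo[3.3.1]nona-3,7-dien-3-yl]-4,6-dimethylnon-6-en-3-yl]oxy}dimethylsilane | CC/C=C(\C)C[C@@H](C)[C@H](O[Si](C)(C)C(C)(C)C)[C@@H](C)C1=C[C@H]2O[C@@](CC)(O1)C(C)=C[C@@H]2C
F8 | step 14 | tert-butyl{[(2R,3S,4R,6E)-2-[(1S,5S,6S)-1-ethyl-4-iodo-6,8-dimethyl-2,9-dioxabicyclo[3.3.1]nona-3,7-dien-3-yl]-4,6-dimethylnon-6-en-3-yl]oxy}dimethylsilane | CC/C=C(\C)C[C@@H](C)[C@H](O[Si](C)(C)C(C)(C)C)[C@@H](C)C1=C(I)[C@H]2O[C@@](CC)(O1)C(C)=C[C@@H]2C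
F0 | step 13 | none | none
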